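**Retrosynthetic overview**
1. Target ⇒ diol 29 by two late O-acylations; 29 ⇒ epoxy acid 20 + alkenyl boronate 24 by a decarboxylative radical–polar [3+2] annulation that forms C2–C3 and C4–C5 and closes the cyclopentane last.
2. Enabling feature: in 20 the C5–C6 epoxide of the seven-membered ring lies syn to the CH2CO2H arm on the adjacent quaternary C1. The carbanion born at C4 is therefore 5-exo to C5, must attack anti to the epoxide oxygen (trans ring fusion), and leaves that oxygen as the C6 α-hydroxyl.
3. 20 ⇒ cis-dienol 14 by Eschenmoser–Claisen rearrangement (C1 quaternary center from the C6 carbinol), then iodolactonization and epoxide closure (the arm returns oxygen to C5–C6 on its own face).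
4. 14 ⇒ cycloheptadienone 11 (Luche reduction, 1,4-cis) ⇒ acyclic trienone 10 (ring-closing metathesis, C8=C9) ⇒ butenolide 6 (ring-closing metathesis, fixes the Z C1=C5 alkene) ⇒ acrolein + methallylstannane (Keck allylation, the only external source of chirality).
5. Ring order: temporary butenolide (opened), seven-membered ring, temporary γ-lactone (opened to the epoxide), cyclopentane.

Key step: step 15

Remark: atoms carry the daucane numbering of the target throughout (C1 quaternary ring-fusion carbon with the methyl, C2 and C3 ring CH2, C4 isopropyl carbinol, C5 ring-fusion CH, C6 benzoyloxy carbon, C7 ring CH2, C8 methyl-bearing alkene carbon, C9 alkene CH, C10 angeloyloxy carbon); α is the face of the C6 and C10 oxygens, β the face of the C1 methyl.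

Step 1
Reactants: 1 acrolein; 2 tributyl(2-methylallyl)stannane
Product: 4 (S)-5-methylhexa-1,5-dien-3-ol, via stannyl ether 3 (not isolated)
Conditions: Ti(OiPr)4 (10 mol%), (S)-BINOL (20 mol%), 4 Å MS, CH2Cl2, −20 °C; aq. NaHCO3
Reagents that add atoms: none
Why: Keck asymmetric allylation, in which the BINOL–titanium Lewis acid should shield one aldehyde face so that the methallyl group sets the C6 carbinol as S ((S)-BINOL chosen by analogy with its sense for aryl and alkenyl aldehydes).

Step 2
Reactants: 4 (S)-5-methylhexa-1,5-dien-3-ol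
Product: 5 (S)-5-methylhexa-1,5-dien-3-yl 2-methylprop-2-enoate
Conditions: Et3N, DMAP (cat.), CH2Cl2, 0 °C
Reagents that add atoms: methacryloyl chloride, C=C(C)C(Cl)=O
Why: Plain O-acylation of a secondary allylic alcohol, which leaves the stereocenter untouched.

Step 3
Reactants: 5 (S)-5-methylhexa-1,5-dien-3-yl 2-methylprop-2-enoate
Product: 6 (S)-3-methyl-5-(2-methylprop-2-en-1-yl)furan-2(5H)-one
Conditions: second-generation Grubbs catalyst (5 mol%), toluene, 80 °C
Reagents that add atoms: none
Why: Ring-closing metathesis of the vinyl group with the methacrylate should give the butenolide, whose ring fixes the cis (Z) geometry of the future C1=C5 alkene, while the methallyl group cannot close an unstrained ring.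

Step 4
Reactants: 6 (S)-3-methyl-5-(2-methylprop-2-en-1-yl)furan-2(5H)-one
Product: 8 (S,Z)-N-methoxy-N,2,6-trimethyl-4-(triethylsilyloxy)hepta-2,6-dienamide, via magnesium alkoxide 7 (not isolated)
Conditions: MeNH(OMe)·HCl, i-PrMgCl, THF, −20 °C; then TESCl, imidazole (cat.), 0 °C
Reagents that add atoms: N,O-dimethylhydroxylamine hydrochloride, CNOC.Cl; chlorotriethylsilane, CC[Si](Cl)(CC)CC
Why: Aminolysis of the lactone by the magnesium amide (Weinreb amide formation) opens the ring with the Z alkene intact, and silylation in the same flask should stop relactonization.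

Step 5
Reactants: 8 (S,Z)-N-methoxy-N,2,6-trimethyl-4-(triethylsilyloxy)hepta-2,6-dienamide
Product: 10 (S,Z)-4,8-dimethyl-6-(triethylsilyloxy)nona-1,4,8-trien-3-one, via tetrahedral adduct 9 (not isolated)
Conditions: THF, −78 → 0 °C; aq. NH4Cl
Reagents that add atoms: vinylmagnesium bromide, C=C[Mg]Br
Why: Weinreb ketone synthesis, in which the chelated tetrahedral adduct should prevent a second addition and release the vinyl ketone only on work-up.

Step 6
Reactants: 10 (S,Z)-4,8-dimethyl-6-(triethylsilyloxy)nona-1,4,8-trien-3-one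
Product: 11 (S)-2,6-dimethyl-4-(triethylsilyloxy)cyclohepta-2,6-dien-1-one
Conditions: second-generation Hoveyda–Grubbs catalyst (5 mol%), toluene (5 mM), 80 °C
Reagents that add atoms: none
Why: Ring-closing metathesis of the vinyl ketone with the 1,1-disubstituted alkene should close the seven-membered ring and form the trisubstituted C8=C9 alkene, the cis C1=C5 alkene holding the two chain ends together.

Step 7
Reactants: 11 (S)-2,6-dimethyl-4-(triethylsilyloxy)cyclohepta-2,6-dien-1-one
Product: 12 (1R,4S)-2,6-dimethyl-4-(triethylsilyloxy)cyclohepta-2,6-dien-1-ol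
Conditions: NaBH4, CeCl3·7H2O, MeOH, −78 °C
Reagents that add atoms: none
Why: Luche 1,2-reduction, in which hydride should add to the C10 carbonyl from the face opposite to the C6 silyloxy group and so place the two oxygens cis (C10 becomes R).

Step 8
Reactants: 12 (1R,4S)-2,6-dimethyl-4-(triethylsilyloxy)cyclohepta-2,6-dien-1-ol
Product: 13 tert-butyl{[(1R,4S)-2,6-dimethyl-4-(triethylsilyloxy)cyclohepta-2,6-dien-1-yl]oxy}dimethylsilane
Conditions: 2,6-lutidine, CH2Cl2, −78 °C
Reagents that add atoms: tert-butyldimethylsilyl trifluoromethanesulfonate, CC(C)(C)[Si](C)(C)OS(=O)(=O)C(F)(F)F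
Why: Silylation of the doubly allylic C10 alcohol under buffered conditions that should avoid ionization.

Step 9
Reactants: 13 tert-butyl{[(1R,4S)-2,6-dimethyl-4-(triethylsilyloxy)cyclohepta-2,6-dien-1-yl]oxy}dimethylsilane
Product: 14 (1S,4R)-4-(tert-butyldimethylsilyloxy)-3,6-dimethylcyclohepta-2,5-dien-1-ol
Conditions: PPTS (cat.), MeOH, 0 °C
Reagents that add atoms: none
Why: Acid-catalyzed methanolysis should remove only the triethylsilyl ether, which is far more labile than the tert-butyldimethylsilyl ether, and free the C6 allylic alcohol.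

Step 10
Reactants: 14 (1S,4R)-4-(tert-butyldimethylsilyloxy)-3,6-dimethylcyclohepta-2,5-dien-1-ol
Product: 16 2-[(1S,7R)-7-(tert-butyldimethylsilyloxy)-1,5-dimethylcyclohepta-2,5-dien-1-yl]-N,N-dimethylacetamide, via ketene N,O-acetal 15 (not isolated)
Conditions: xylene, 140 °C
Reagents that add atoms: N,N-dimethylacetamide dimethyl acetal, CC(OC)(OC)N(C)C
Why: Eschenmoser–Claisen rearrangement, a suprafacial [3,3] shift that should deliver the acetamide arm to C1 on the face from which the C6 oxygen leaves (α), setting the quaternary center and moving the alkene to C5=C6.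

Step 11
Reactants: 16 2-[(1S,7R)-7-(tert-butyldimethylsilyloxy)-1,5-dimethylcyclohepta-2,5-dien-1-yl]-N,N-dimethylacetamide
Product: 18 iodolactone (γ-lactone from the C1 arm to O–C5 on the α face, 6β-iodo, 10α-silyloxy), via iminium lactone 17 (not isolated)
Conditions: THF/H2O, 0 °C → rt, dark
Reagents that add atoms: iodine, II; water, O
Why: Iodolactonization of a γ,δ-unsaturated amide, in which the amide oxygen should attack C5 (5-exo) from the face of the arm while iodine adds anti at C6, hydrolysis of the iminium ion then giving the lactone.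

Step 12
Reactants: 18 iodolactone
Product: 20 2-[10α-(tert-butyldimethylsilyloxy)-5α,6α-epoxy-1β,8-dimethylcyclohept-8-en-1-yl]acetic acid, via iodohydrin carboxylate 19 (not isolated)
Conditions: THF/H2O, 0 °C → rt; then 1 M HCl to pH 4, 0 °C
Reagents that add atoms: lithium hydroxide, [Li+].[OH-]
Why: Saponification frees the C5 alkoxide, which should displace the anti iodide at C6 with inversion (intramolecular Williamson ether synthesis) to give the epoxide on the face of the acetic acid arm.

Step 13
Reactants: 21 3-methylbutan-2-one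
Product: 23 3-methylbut-1-en-2-yl trifluoromethanesulfonate, via lithium enolate 22 (not isolated)
Conditions: LDA, THF, −78 °C; then PhNTf2, −78 → 0 °C
Reagents that add atoms: N-phenylbis(trifluoromethanesulfonimide), O=S(=O)(N(c1ccccc1)S(=O)(=O)C(F)(F)F)C(F)(F)F
Why: Kinetic deprotonation at the methyl group followed by O-triflation of the enolate should give the less substituted alkenyl triflate.

Step 14
Reactants: 23 3-methylbut-1-en-2-yl trifluoromethanesulfonate
Product: 24 4,4,5,5-tetramethyl-2-(3-methylbut-1-en-2-yl)-1,3,2-dioxaborolane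
Conditions: PdCl2(PPh3)2 (3 mol%), PPh3, KOPh, toluene, 50 °C
Reagents that add atoms: bis(pinacolato)diboron, CC1(C)OB(OC1(C)C)B1OC(C)(C)C(C)(C)O1
Why: Miyaura borylation of an alkenyl triflate, a palladium-catalyzed cross-coupling that should keep the position of the double bond.

Step 15
Reactants: 20 2-[10α-(tert-butyldimethylsilyloxy)-5α,6α-epoxy-1β,8-dimethylcyclohept-8-en-1-yl]acetic acid; 24 4,4,5,5-tetramethyl-2-(3-methylbut-1-en-2-yl)-1,3,2-dioxaborolane
Product: 29 (1S,4R,5S,6S,10R)-10-(tert-butyldimethylsilyloxy)dauc-8-ene-4,6-diol, via alkyl radical 25 (not isolated), via α-boryl radical 26 (not isolated), via α-boryl carbanion 27 (not isolated), via boronate alkoxide 28 (not isolated)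
Conditions: Cs2CO3, 24 (2 equiv), 4CzIPN (2 mol%), DMF, blue LEDs, rt; then H2O2, aq. NaOH, THF, 0 °C
Reagents that add atoms: hydrogen peroxide, OO
Why: Proposed new method: photoexcited 4CzIPN oxidizes the cesium carboxylate of 20, loss of CO2 gives the primary C2 radical 25, which adds to the CH2 terminus of 24; the tertiary α-boryl radical 26 is reduced by the photocatalyst radical anion to carbanion 27 (radical–polar crossover), which opens the epoxide at C5 by SN2 attack, and the C–B bond of 28 is then oxidized with retention. The closest known reaction type is the photoredox decarboxylative radical addition–polar cyclization of carboxylic acids with alkenyl boronates that carry a halide leaving group (3-exo-tet closure to cyclopropyl boronates); here the leaving group is an epoxide on the radical precursor and the ring is five-membered. The cyclopentane closes in anionic 5-exo-tet mode after an intermolecular radical C2–C3 bond formation, so the step is a formal [3+2] annulation. C5 is set by inversion at the epoxide carbon, which puts C4 on the β face and gives the trans ring fusion while the former epoxide oxygen stays α at C6; C4 is set by the approach of the planar carbanion with the branched isopropyl group on the open α side next to H5 and the flat, conformationally small dioxaborolane on the crowded β side next to C6 and the C1 methyl, and the oxidation keeps that configuration. The step needs 5-exo attack at C5 instead of 6-endo attack at C6, and ring closure instead of protonation of 27; the two-atom tether from C1 with arm and epoxide on the same face allows collinear backside attack only at C5, and the substrate is used as its dry cesium salt in an aprotic medium.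

Step 16
Reactants: 29 (1S,4R,5S,6S,10R)-10-(tert-butyldimethylsilyloxy)dauc-8-ene-4,6-diol
Product: 30 (1S,4R,5S,6S,10R)-10-(tert-butyldimethylsilyloxy)-4-hydroxydauc-8-en-6-yl benzoate
Conditions: pyridine, DMAP (cat.), CH2Cl2, 0 °C → rt
Reagents that add atoms: benzoyl chloride, O=C(Cl)c1ccccc1
Why: Acylation should take place only at the secondary C6 hydroxyl, the tertiary C4 hydroxyl being too hindered.

Step 17
Reactants: 30 (1S,4R,5S,6S,10R)-10-(tert-butyldimethylsilyloxy)-4-hydroxydauc-8-en-6-yl benzoate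
Product: 31 (1S,4R,5S,6S,10R)-4,10-dihydroxydauc-8-en-6-yl benzoate
Conditions: HF·pyridine, pyridine, THF, 0 °C → rt
Reagents that add atoms: none
Why: Fluoride-mediated desilylation under buffered, non-basic conditions should free the C10 hydroxyl without benzoate migration.

Step 18
Reactants: 31 (1S,4R,5S,6S,10R)-4,10-dihydroxydauc-8-en-6-yl benzoate
Product: 32 (1S,4R,5S,6S,10R)-6-benzoyloxy-4-hydroxydauc-8-en-10-yl (Z)-2-methylbut-2-enoate (target)
Conditions: Cs2CO3, MeCN, rt
Reagents that add atoms: angelic anhydride, C/C=C(/C)C(=O)OC(=O)/C(C)=C\C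
Why: O-acylation of the allylic C10 alcohol with the anhydride under mild carbonate base should install the angelate with retention at C10 and without isomerization of the Z alkene to the tiglate, the tertiary C4 hydroxyl staying free.

**Compound list**
1 | acrolein | C=CC=O | starting material
2 | tributyl(2-methylallyl)stannane | CC(=C)C[Sn](CCCC)(CCCC)CCCC | starting material
3 | (S)-tributyl[(5-methylhexa-1,5-dien-3-yl)oxy]stannane | C=C[C@@H](O[Sn](CCCC)(CCCC)CCCC)CC(C)=C | intermediate
4 | (S)-5-methylhexa-1,5-dien-3-ol | C=C[C@@H](O)CC(C)=C | intermediate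
5 | (S)-5-methylhexa-1,5-dien-3-yl 2-methylprop-2-enoate | C=C(C)C(=O)O[C@H](C=C)CC(C)=C | intermediate
6 | (S)-3-methyl-5-(2-methylprop-2-en-1-yl)furan-2(5H)-one | CC1=C[C@H](CC(C)=C)OC1=O | intermediate
7 | chloromagnesium alkoxide of (S,Z)-4-hydroxy-N-methoxy-N,2,6-trimethylhepta-2,6-dienamide | CON(C)C(=O)/C(C)=C\[C@@H](O[Mg]Cl)CC(C)=C | intermediate
8 | (S,Z)-N-methoxy-N,2,6-trimethyl-4-(triethylsilyloxy)hepta-2,6-dienamide | CON(C)C(=O)/C(C)=C\[C@@H](O[Si](CC)(CC)CC)CC(C)=C | intermediate
9 | bromomagnesium alkoxide of the tetrahedral vinyl adduct of 8 | C=CC(O[Mg]Br)(N(C)OC)/C(C)=C\[C@@H](O[Si](CC)(CC)CC)CC(C)=C | intermediate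
10 | (S,Z)-4,8-dimethyl-6-(triethylsilyloxy)nona-1,4,8-trien-3-one | C=CC(=O)/C(C)=C\[C@@H](O[Si](CC)(CC)CC)CC(C)=C | intermediate
11 | (S)-2,6-dimethyl-4-(triethylsilyloxy)cyclohepta-2,6-dien-1-one | O=C1C=C(C)C[C@H](O[Si](CC)(CC)CC)C=C1C | intermediate
12 | (1R,4S)-2,6-dimethyl-4-(triethylsilyloxy)cyclohepta-2,6-dien-1-ol | O[C@@H]1C=C(C)C[C@H](O[Si](CC)(CC)CC)C=C1C | intermediate
13 | tert-butyl{[(1R,4S)-2,6-dimethyl-4-(triethylsilyloxy)cyclohepta-2,6-dien-1-yl]oxy}dimethylsilane | CC(C)(C)[Si](C)(C)O[C@@H]1C=C(C)C[C@H](O[Si](CC)(CC)CC)C=C1C | intermediate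
14 | (1S,4R)-4-(tert-butyldimethylsilyloxy)-3,6-dimethylcyclohepta-2,5-dien-1-ol | CC(C)(C)[Si](C)(C)O[C@@H]1C=C(C)C[C@H](O)C=C1C | intermediate
15 | ketene N,O-acetal of 14 (O-[1-(dimethylamino)vinyl] ether at C6) | CC(C)(C)[Si](C)(C)O[C@@H]1C=C(C)C[C@H](OC(=C)N(C)C)C=C1C | intermediate
16 | 2-[(1S,7R)-7-(tert-butyldimethylsilyloxy)-1,5-dimethylcyclohepta-2,5-dien-1-yl]-N,N-dimethylacetamide | CC(C)(C)[Si](C)(C)O[C@@H]1C=C(C)CC=C[C@]1(C)CC(=O)N(C)C | intermediate
17 | iminium lactone iodide (O–C5 α, 6β-iodo, dimethyliminium in place of the lactone carbonyl) | CC(C)(C)[Si](C)(C)O[C@@H]1C=C(C)C[C@@H](I)[C@@H]2OC(=[N+](C)C)C[C@]12C.[I-] | intermediate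
18 | iodolactone: cis-fused γ-lactone from the C1 acetic acid arm to O–C5 (α), 6β-iodo, 10α-(tert-butyldimethylsilyloxy), 1β,8-dimethyl, C8=C9 alkene | CC(C)(C)[Si](C)(C)O[C@@H]1C=C(C)C[C@@H](I)[C@@H]2OC(=O)C[C@]12C | intermediate
19 | lithium 2-[10α-(tert-butyldimethylsilyloxy)-5α-hydroxy-6β-iodo-1β,8-dimethylcyclohept-8-en-1-yl]acetate | CC(C)(C)[Si](C)(C)O[C@@H]1C=C(C)C[C@@H](I)[C@H](O)[C@]1(C)CC(=O)[O-].[Li+] | intermediate
20 | 2-[10α-(tert-butyldimethylsilyloxy)-5α,6α-epoxy-1β,8-dimethylcyclohept-8-en-1-yl]acetic acid | CC(C)(C)[Si](C)(C)O[C@@H]1C=C(C)C[C@@H]2O[C@@H]2[C@]1(C)CC(=O)O | intermediate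
21 | 3-methylbutan-2-one | CC(=O)C(C)C | starting material
22 | lithium 3-methylbut-1-en-2-olate | [Li+].[O-]C(=C)C(C)C | intermediate
23 | 3-methylbut-1-en-2-yl trifluoromethanesulfonate | C=C(OS(=O)(=O)C(F)(F)F)C(C)C | intermediate
24 | 4,4,5,5-tetramethyl-2-(3-methylbut-1-en-2-yl)-1,3,2-dioxaborolane | C=C(C(C)C)B1OC(C)(C)C(C)(C)O1 | intermediate
25 | primary C2 radical from decarboxylation of 20 | CC(C)(C)[Si](C)(C)O[C@@H]1C=C(C)C[C@@H]2O[C@@H]2[C@]1(C)[CH2] | intermediate
26 | tertiary α-boryl radical at C4 (adduct of 25 and 24) | CC(C)(C)[Si](C)(C)O[C@@H]1C=C(C)C[C@@H]2O[C@@H]2[C@]1(C)CC[C](C(C)C)B1OC(C)(C)C(C)(C)O1 | intermediate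
27 | cesium α-boryl carbanion at C4 | CC(C)(C)[Si](C)(C)O[C@@H]1C=C(C)C[C@@H]2O[C@@H]2[C@]1(C)CC[C-](C(C)C)B1OC(C)(C)C(C)(C)O1.[Cs+] | intermediate
28 | cesium 4β-(pinacolboryl)-10α-(tert-butyldimethylsilyloxy)dauc-8-en-6α-olate (trans-fused) | CC(C)(C)[Si](C)(C)O[C@@H]1C=C(C)C[C@H]([O-])[C@@H]2[C@]1(C)CC[C@@]2(B1OC(C)(C)C(C)(C)O1)C(C)C.[Cs+] | intermediate
29 | (1S,4R,5S,6S,10R)-10-(tert-butyldimethylsilyloxy)dauc-8-ene-4,6-diol | CC(C)(C)[Si](C)(C)O[C@@H]1C=C(C)C[C@H](O)[C@@H]2[C@]1(C)CC[C@@]2(O)C(C)C | intermediate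
30 | (1S,4R,5S,6S,10R)-10-(tert-butyldimethylsilyloxy)-4-hydroxydauc-8-en-6-yl benzoate | CC(C)(C)[Si](C)(C)O[C@@H]1C=C(C)C[C@H](OC(=O)c2ccccc2)[C@@H]2[C@]1(C)CC[C@@]2(O)C(C)C | intermediate
31 | (1S,4R,5S,6S,10R)-4,10-dihydroxydauc-8-en-6-yl benzoate | O[C@@H]1C=C(C)C[C@H](OC(=O)c2ccccc2)[C@@H]2[C@]1(C)CC[C@@]2(O)C(C)C | intermediate
32 | (1S,4R,5S,6S,10R)-6-benzoyloxy-4-hydroxydauc-8-en-10-yl (Z)-2-methylbut-2-enoate | C/C=C(/C)C(=O)O[C@@H]1C=C(C)C[C@H](OC(=O)c2ccccc2)[C@@H]2[C@]1(C)CC[C@@]2(O)C(C)C | target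

**Step count and risks**
Total step count: 18. Longest linear sequence: 16 steps (steps 1–12 and 15–18; steps 13–14 make the boronate).

Steps most likely to fail:

Step 15 (proposed new method). Protonation of the α-boryl carbanion may outrun the strained trans ring closure, and the facial selectivity at C4 may be poor. The fallback uses known chemistry only, sets out from 18 and comes back at 29. Potassium carbonate in methanol should convert 18 into epoxy methyl ester F1. LiBH4 should reduce it to epoxy alcohol F2, and iodine, triphenylphosphine and imidazole should give epoxy iodide F3. Alkylation of 2-lithio-1,3-dithiane should give dithiane F4. n-BuLi in THF/HMPA should then close the ring by 5-exo opening of the epoxide with inversion, giving spiro dithiane alcohol F5. MeI and CaCO3 in aqueous acetonitrile should unmask hydroxy cyclopentanone F6. i-PrMgCl/CeCl3 should add from the α face, opposite to the C1 methyl, to return 29.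

Step 7. Facial discrimination in the hydride delivery may be poor, because the directing silyloxy group is remote (1,4) from the carbonyl. The fallback sets out from 10 and comes back at 13. Corey–Bakshi–Shibata reduction of the acyclic trienone 10 with (S)-Me-CBS and catecholborane should set C10 under reagent control and give dienol F7. TBSOTf and 2,6-lutidine should give bis-silyl ether F8. Ring-closing metathesis with the second-generation Hoveyda–Grubbs catalyst should then return 13.

Step 10. Elimination or ionization of the allylic alcohol at 140 °C may outrun the hindered [3,3] shift that builds a quaternary center next to a silyloxy-bearing carbon. The fallback sets out from 14 and comes back at 18, and moves from the neutral thermal amide acetal manifold to the low-temperature ester enolate manifold. Acetylation (Ac2O, pyridine) should give acetate F9. Ireland–Claisen rearrangement (LDA, TMSCl, THF, −78 °C to reflux, then aqueous work-up) should give acid F10. Iodolactonization (I2, NaHCO3, MeCN) should return 18.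

Further compounds
F1 | step 15 | methyl 2-[10α-(tert-butyldimethylsilyloxy)-5α,6α-epoxy-1β,8-dimethylcyclohept-8-en-1-yl]acetate | CC(C)(C)[Si](C)(C)O[C@@H]1C=C(C)C[C@@H]2O[C@@H]2[C@]1(C)CC(=O)OC
F2 | step 15 | 2-[10α-(tert-butyldimethylsilyloxy)-5α,6α-epoxy-1β,8-dimethylcyclohept-8-en-1-yl]ethanol | CC(C)(C)[Si](C)(C)O[C@@H]1C=C(C)C[C@@H]2O[C@@H]2[C@]1(C)CCO
F3 | step 15 | 10α-(tert-butyldimethylsilyloxy)-5α,6α-epoxy-1α-(2-iodoethyl)-1β,8-dimethylcyclohept-8-ene | CC(C)(C)[Si](C)(C)O[C@@H]1C=C(C)C[C@@H]2O[C@@H]2[C@]1(C)CCI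
F4 | step 15 | 2-{2-[10α-(tert-butyldimethylsilyloxy)-5α,6α-epoxy-1β,8-dimethylcyclohept-8-en-1-yl]ethyl}-1,3-dithiane | CC(C)(C)[Si](C)(C)O[C@@H]1C=C(C)C[C@@H]2O[C@@H]2[C@]1(C)CCC1SCCCS1
F5 | step 15 | trans-fused bicyclic alcohol with C4 as a spiro 1,3-dithiane (6α-hydroxy, 10α-silyloxy, 1β,8-dimethyl, C8=C9 alkene) | CC(C)(C)[Si](C)(C)O[C@@H]1C=C(C)C[C@H](O)[C@@H]2[C@]1(C)CCC23SCCCS3
F6 | step 15 | trans-fused 10α-(tert-butyldimethylsilyloxy)-6α-hydroxy-1β,8-dimethylbicyclo[5.3.0]dec-8-en-4-one (target numbering) | CC(C)(C)[Si](C)(C)O[C@@H]1C=C(C)C[C@H](O)[C@@H]2[C@]1(C)CCC2=O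
F7 | step 7 | (3R,6S,Z)-4,8-dimethyl-6-(triethylsilyloxy)nona-1,4,8-trien-3-ol | C=C[C@@H](O)/C(C)=C\[C@@H](O[Si](CC)(CC)CC)CC(C)=C
F8 | step 7 | (3R,6S,Z)-3-(tert-butyldimethylsilyloxy)-4,8-dimethyl-6-(triethylsilyloxy)nona-1,4,8-triene | C=C[C@@H](O[Si](C)(C)C(C)(C)C)/C(C)=C\[C@@H](O[Si](CC)(CC)CC)CC(C)=C
F9 | step 10 | (1S,4R)-4-(tert-butyldimethylsilyloxy)-3,6-dimethylcyclohepta-2,5-dien-1-yl acetate | CC(C)(C)[Si](C)(C)O[C@@H]1C=C(C)C[C@H](OC(C)=O)C=C1C
F10 | step 10 | 2-[(1S,7R)-7-(tert-butyldimethylsilyloxy)-1,5-dimethylcyclohepta-2,5-dien-1-yl]acetic acid | CC(C)(C)[Si](C)(C)O[C@@H]1C=C(C)CC=C[C@]1(C)CC(=O)O
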